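**Retrosynthetic overview**

1. The flavanone is unfolded into one linear, masked poly-β-carbonyl chain, compound 12: an (S)-δ-hydroxy-β-diketone whose last two carbonyls (C7, C5) are held as a 1,3-dioxin-4-one. In one operation ring C closes first (O1–C8a, cyclodehydration) and ring A second (C4a–C5, acylketene electrocyclisation).
2. Enabling feature: ring A carries oxygen on C8a, C7 and C5 in alternation with the C4 carbonyl, so C4–C4a–C8a–C8–C7–C6–C5 is a tetraketide. Its C8a carbonyl lies δ to the C2 carbinol oxygen (six-membered hemiketal), and C4a lies six atoms from C5.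
3. 12 ⇒ β-hydroxy ester 9 + dianion of keto-dioxinone 11 (Claisen, C4–C4a); 11 ⇒ dioxinone 10 + acetyl chloride.
4. 9 ⇒ β-keto ester 8 by asymmetric transfer hydrogenation (sets C2) ⇒ benzoate 7 + methyl acetate.
5. 7 (ring B) ⇒ methyl 3-bromo-4-hydroxybenzoate 1 by iodination, O-methylation, iodide-selective Suzuki–Miyaura dienylation and Negishi prenylation. Ring order: B (bought), then C, then A.

Key step: step 10

Remark: Ar = 4-methoxy-3-[(1E)-3-methylbuta-1,3-dien-1-yl]-5-(3-methylbut-2-en-1-yl)phenyl; the atom numbers O1 and C2–C8a of the final chromanone are also used for the open-chain compounds; the sense of induction in step 7 is assumed to follow that of simple aryl ketones.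

**Route**

Step 1
Reactants: 1 methyl 3-bromo-4-hydroxybenzoate
Product: 2 methyl 3-bromo-4-hydroxy-5-iodobenzoate
Conditions: NIS (1.05 equiv), TsOH·H2O (10 mol %), MeCN, rt
Reagents that add atoms: N-iodosuccinimide, O=C1CCC(=O)N1I
Why: Electrophilic aromatic iodination, directed by the phenol to its only free ortho position because the para position carries the ester.

Step 2
Reactants: 2 methyl 3-bromo-4-hydroxy-5-iodobenzoate
Product: 3 methyl 3-bromo-5-iodo-4-methoxybenzoate
Conditions: MeI, K2CO3, DMF, rt
Reagents that add atoms: iodomethane, CI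
Why: Williamson ether synthesis on an acidic 2,6-dihalophenol; the methyl ester is inert to K2CO3.

Step 3
Reactants: 4 2-methylbut-1-en-3-yne
Product: 5 4,4,5,5-tetramethyl-2-[(1E)-3-methylbuta-1,3-dien-1-yl]-1,3,2-dioxaborolane
Conditions: pinacolborane (1.1 equiv), Cp2Zr(H)Cl (5 mol %), Et3N (10 mol %), sealed tube, 50 °C
Reagents that add atoms: pinacolborane, B1OC(C)(C)C(C)(C)O1
Why: Zirconium-hydride-catalysed hydroboration of a terminal alkyne; syn addition with boron at the terminal carbon should give the (E)-dienylboronate and leave the 1,1-disubstituted alkene alone.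

Step 4
Reactants: 3 methyl 3-bromo-5-iodo-4-methoxybenzoate; 5 4,4,5,5-tetramethyl-2-[(1E)-3-methylbuta-1,3-dien-1-yl]-1,3,2-dioxaborolane
Product: 6 methyl 3-bromo-4-methoxy-5-[(1E)-3-methylbuta-1,3-dien-1-yl]benzoate
Conditions: Pd(PPh3)4 (3 mol %), K2CO3 (aq.), THF, 50 °C
Reagents that add atoms: none
Why: Suzuki–Miyaura coupling; zerovalent palladium inserts into C–I much faster than into C–Br, so only the iodide should couple, with retention of the alkene geometry.

Step 5
Reactants: 6 methyl 3-bromo-4-methoxy-5-[(1E)-3-methylbuta-1,3-dien-1-yl]benzoate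
Product: 7 methyl 4-methoxy-3-[(1E)-3-methylbuta-1,3-dien-1-yl]-5-(3-methylbut-2-en-1-yl)benzoate
Conditions: prenyl bromide, Zn dust, LiCl, THF, 0 °C (forms prenylzinc bromide); then 6, Pd(OAc)2 (2 mol %), CPhos (4 mol %), THF, rt
Reagents that add atoms: prenyl bromide, CC(C)=CCBr
Why: Negishi coupling of the allylzinc halide made in the flask by zinc insertion into prenyl bromide; the biarylphosphine CPhos is known to steer such couplings to the linear (α-bound) prenyl arene, and the organozinc tolerates the ester.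

Step 6
Reactants: 7 methyl 4-methoxy-3-[(1E)-3-methylbuta-1,3-dien-1-yl]-5-(3-methylbut-2-en-1-yl)benzoate
Product: 8 methyl 3-Ar-3-oxopropanoate
Conditions: MeOAc (3 equiv), LiHMDS (3 equiv), THF, −78 °C → 0 °C; AcOH quench
Reagents that add atoms: methyl acetate, CC(=O)OC
Why: Crossed Claisen condensation; the benzoate has no α-hydrogen, the product is drained as its stabilised enolate, and methyl acetate excludes ester scrambling.

Step 7
Reactants: 8 methyl 3-Ar-3-oxopropanoate
Product: 9 methyl (3S)-3-Ar-3-hydroxypropanoate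
Conditions: RuCl[(S,S)-TsDPEN](p-cymene) (1 mol %), HCO2H/Et3N (5:2), DMF, 40 °C
Reagents that add atoms: none
Why: Noyori asymmetric transfer hydrogenation of an aryl ketone; the (S,S)-ligand should deliver hydride to the face that gives the (S)-carbinol through the CH/π-organised six-membered transition state, and the ruthenium hydride does not reduce the isolated or conjugated C=C bonds.

Step 8
Reactants: 10 2,2,6-trimethyl-4H-1,3-dioxin-4-one
Product: 11 2,2-dimethyl-6-(2-oxopropyl)-4H-1,3-dioxin-4-one
Conditions: LiHMDS (1.0 equiv), THF, −78 °C; AcCl (0.5 equiv), −78 °C → −20 °C; AcOH quench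
Reagents that add atoms: acetyl chloride, CC(=O)Cl
Why: γ-Acylation of the lithium dienolate of the dioxinone (vinylogous Claisen condensation); the second equivalent of dienolate takes up the more acidic product.

Step 9
Reactants: 9 methyl (3S)-3-Ar-3-hydroxypropanoate; 11 2,2-dimethyl-6-(2-oxopropyl)-4H-1,3-dioxin-4-one
Product: 12 6-[(6S)-6-Ar-6-hydroxy-2,4-dioxohexyl]-2,2-dimethyl-4H-1,3-dioxin-4-one
Conditions: 11 (3.5 equiv), LDA (7 equiv), THF, −78 °C → −40 °C; then 9, −78 °C → −20 °C; AcOH quench
Reagents that add atoms: none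
Why: Claisen condensation of a β-dicarbonyl dianion through its terminal, most nucleophilic carbon with an ester; the hydroxyl rides through as its lithium alkoxide at low temperature and the stereocenter is not touched.

Step 10
Reactants: 12 6-[(6S)-6-Ar-6-hydroxy-2,4-dioxohexyl]-2,2-dimethyl-4H-1,3-dioxin-4-one
Product: 15 (2S)-5,7-dihydroxy-2-Ar-2,3-dihydro-4H-chromen-4-one, via dihydropyranone 13 (not isolated), via acylketene 14 (not isolated)
Conditions: TsOH·H2O (5 mol %), toluene, rt; then NaHCO3, 4 Å MS, dilution to 2 mM, 110 °C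
Reagents that add atoms: none
Why: Proposed new method: catalytic acid makes the C2 hydroxyl add to the C8a ketone (6-exo-trig hemiketalisation) and the hemiketal loses water into conjugation with C4=O, which forms the O1–C8a bond and closes ring C as the vinylogous ester 13; this is the known cyclodehydration of δ-hydroxy-β-diketones to 2,3-dihydro-4H-pyran-4-ones and it is run below the temperature at which the dioxinone opens. At 110 °C the dioxinone loses acetone by the known retro-[4+2] reaction to acylketene 14, enolisation of the C8 methylene gives the dienylketene C4a=C8a–C8=C7–C6=C5=O, and thermal disrotatory 6π-electrocyclisation (equally describable as six-membered C-acylation of the nucleophilic vinylogous-ester carbon C4a by the ketene) closes ring A, after which tautomerisation gives the 5,7-dihydroxy arene. The closest known reaction types are the thermolysis, trapping and aromatisation of diketo-dioxinones in resorcylate synthesis and the dienylketene electrocyclisation that ends the Danheiser benzannulation; new is their union on a dihydropyranone, which turns the folding into the Claisen (phloroglucinol) mode. No stereocenter is created: C2 keeps the (S) configuration from step 7 because its C–O bond is never broken and the second stage is neutral, so neither benzylic ionisation nor base-induced retro-oxa-Michael opening is invited. The selectivity needed is the order and mode of folding, and the substrate secures it: the hydroxyl can reach only C8a through a six-membered ring, and once O1 is bound there no C8a enol oxygen is left to lactonise the ketene to a 4-hydroxy-2-pyranone, while an aldol closure onto C4 would require a bridged bicycle. Molecular sieves take up the water set free in the first stage before the ketene is formed, and high dilution disfavours ketene dimerisation and acylation of the product phenols.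

**Compound list**

1 | methyl 3-bromo-4-hydroxybenzoate | COC(=O)c1ccc(O)c(Br)c1 | starting material
2 | methyl 3-bromo-4-hydroxy-5-iodobenzoate | COC(=O)c1cc(Br)c(O)c(I)c1 | intermediate
3 | methyl 3-bromo-5-iodo-4-methoxybenzoate | COC(=O)c1cc(Br)c(OC)c(I)c1 | intermediate
4 | 2-methylbut-1-en-3-yne | C=C(C)C#C | starting material
5 | 4,4,5,5-tetramethyl-2-[(1E)-3-methylbuta-1,3-dien-1-yl]-1,3,2-dioxaborolane | C=C(C)/C=C/B1OC(C)(C)C(C)(C)O1 | intermediate
6 | methyl 3-bromo-4-methoxy-5-[(1E)-3-methylbuta-1,3-dien-1-yl]benzoate | C=C(C)/C=C/c1cc(C(=O)OC)cc(Br)c1OC | intermediate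
7 | methyl 4-methoxy-3-[(1E)-3-methylbuta-1,3-dien-1-yl]-5-(3-methylbut-2-en-1-yl)benzoate | C=C(C)/C=C/c1cc(C(=O)OC)cc(CC=C(C)C)c1OC | intermediate
8 | methyl 3-Ar-3-oxopropanoate | C=C(C)/C=C/c1cc(C(=O)CC(=O)OC)cc(CC=C(C)C)c1OC | intermediate
9 | methyl (3S)-3-Ar-3-hydroxypropanoate | C=C(C)/C=C/c1cc([C@@H](O)CC(=O)OC)cc(CC=C(C)C)c1OC | intermediate
10 | 2,2,6-trimethyl-4H-1,3-dioxin-4-one | CC1=CC(=O)OC(C)(C)O1 | starting material
11 | 2,2-dimethyl-6-(2-oxopropyl)-4H-1,3-dioxin-4-one | CC(=O)CC1=CC(=O)OC(C)(C)O1 | intermediate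
12 | 6-[(6S)-6-Ar-6-hydroxy-2,4-dioxohexyl]-2,2-dimethyl-4H-1,3-dioxin-4-one | C=C(C)/C=C/c1cc([C@@H](O)CC(=O)CC(=O)CC2=CC(=O)OC(C)(C)O2)cc(CC=C(C)C)c1OC | intermediate
13 | (2S)-2-Ar-6-[(2,2-dimethyl-4-oxo-4H-1,3-dioxin-6-yl)methyl]-2,3-dihydro-4H-pyran-4-one | C=C(C)/C=C/c1cc([C@@H]2CC(=O)C=C(CC3=CC(=O)OC(C)(C)O3)O2)cc(CC=C(C)C)c1OC | intermediate
14 | 4-[(2S)-2-Ar-4-oxo-3,4-dihydro-2H-pyran-6-yl]-3-oxobut-1-en-1-one (acylketene) | C=C(C)/C=C/c1cc([C@@H]2CC(=O)C=C(CC(=O)C=C=O)O2)cc(CC=C(C)C)c1OC | intermediate
15 | (2S)-5,7-dihydroxy-2-{4-methoxy-3-[(1E)-3-methylbuta-1,3-dien-1-yl]-5-(3-methylbut-2-en-1-yl)phenyl}-2,3-dihydro-4H-chromen-4-one | C=C(C)/C=C/c1cc([C@@H]2CC(=O)c3c(O)cc(O)cc3O2)cc(CC=C(C)C)c1OC | target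

**Step count and risks**

Total step count: 10. Longest linear sequence: 8 steps (steps 1, 2, 4, 5, 6, 7, 9, 10).

Steps most likely to fail:

Step 10. In the first stage, water may be eliminated across C2–C3 instead of from the hemiketal, or the dioxinone carbon C6 may attack C4 in an aldol aromatisation before the hydroxyl has closed ring C. Acid may also ionise the benzylic C2–O bond and erode the configuration, or protonate the diene. In the second stage, the ketene may dimerise or acylate product phenols instead of closing ring A. The fallback sets out from 12 and comes back at 15, using known ionic chemistry in separate operations. Compound 12 is cyclodehydrated alone (TsOH cat., CH2Cl2, rt) and the dihydropyranone 13 is isolated. Heating 13 with methanol in toluene at 110 °C (alcohol trapping of a dioxinone-derived acylketene) should give the pyranone β-keto ester methyl 4-[(2S)-2-Ar-4-oxo-3,4-dihydro-2H-pyran-6-yl]-3-oxobutanoate F1. Treating F1 with Mg(OMe)2 in MeOH at rt should close ring A by an intramolecular Claisen (Dieckmann-type) condensation at C4a with aromatisation, giving 15.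

Step 9. Acylation of the alkoxide-bearing ester may be sluggish, the lithium aldolate may undergo retro-aldol cleavage (loss of material and of enantiopurity), or proton transfer may quench the dianion. The fallback sets out from 9 and comes back at 12; it replaces the hard dianion by soft enolisation and a later decarboxylation. Compound 9 is silylated (TBSOTf, 2,6-lutidine) to methyl (3S)-3-Ar-3-[(tert-butyldimethylsilyl)oxy]propanoate F2, which is saponified (LiOH, THF/H2O) to (3S)-3-Ar-3-[(tert-butyldimethylsilyl)oxy]propanoic acid F3. The acid is converted with 1-chloro-N,N,2-trimethylprop-1-en-1-amine into (3S)-3-Ar-3-[(tert-butyldimethylsilyl)oxy]propanoyl chloride F4. Separately, 10 is acylated (LiHMDS; allyl 3-chloro-3-oxopropanoate) to allyl 4-(2,2-dimethyl-4-oxo-4H-1,3-dioxin-6-yl)-3-oxobutanoate F5. The magnesium chelate of this keto ester (MgCl2, pyridine, CH2Cl2) is C-acylated by the acid chloride to allyl 2-{(3S)-3-Ar-3-[(tert-butyldimethylsilyl)oxy]propanoyl}-4-(2,2-dimethyl-4-oxo-4H-1,3-dioxin-6-yl)-3-oxobutanoate F6. Pd(PPh3)4 and morpholine should then remove the allyl ester with decarboxylation to 6-{(6S)-6-Ar-6-[(tert-butyldimethylsilyl)oxy]-2,4-dioxohexyl}-2,2-dimethyl-4H-1,3-dioxin-4-one F7, and HF·pyridine in THF should release 12.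

Step 5. The allyl unit may couple through its γ-carbon (1,1-dimethylallyl isomer), the allylzinc reagent may add to the ester, or the prenyl double bond may migrate. The fallback sets out from 1 and comes back at 7; it installs the prenyl group by a sigmatropic shift instead of a cross-coupling. Compound 1 is O-alkylated with 3-chloro-3-methylbut-1-yne (CuCl2 cat., DBU, MeCN) to methyl 3-bromo-4-[(2-methylbut-3-yn-2-yl)oxy]benzoate F8. Semihydrogenation (H2, Pd/CaCO3 poisoned with Pb(OAc)2, quinoline) should give methyl 3-bromo-4-[(2-methylbut-3-en-2-yl)oxy]benzoate F9. Aromatic Claisen rearrangement (N,N-diethylaniline, 150 °C) moves the allyl unit with inversion to the free ortho carbon, which should give methyl 3-bromo-4-hydroxy-5-(3-methylbut-2-en-1-yl)benzoate F10. Methylation (MeI, K2CO3, DMF) should give methyl 3-bromo-4-methoxy-5-(3-methylbut-2-en-1-yl)benzoate F11, and Suzuki–Miyaura coupling of this bromide with 5 (Pd(OAc)2, SPhos, K3PO4, toluene/H2O, 80 °C) should give 7.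

**Further compounds**

F1 | step 10 | methyl 4-[(2S)-2-Ar-4-oxo-3,4-dihydro-2H-pyran-6-yl]-3-oxobutanoate | C=C(C)/C=C/c1cc([C@@H]2CC(=O)C=C(CC(=O)CC(=O)OC)O2)cc(CC=C(C)C)c1OC
F2 | step 9 | methyl (3S)-3-Ar-3-[(tert-butyldimethylsilyl)oxy]propanoate | C=C(C)/C=C/c1cc([C@@H](O[Si](C)(C)C(C)(C)C)CC(=O)OC)cc(CC=C(C)C)c1OC
F3 | step 9 | (3S)-3-Ar-3-[(tert-butyldimethylsilyl)oxy]propanoic acid | C=C(C)/C=C/c1cc([C@@H](O[Si](C)(C)C(C)(C)C)CC(=O)O)cc(CC=C(C)C)c1OC
F4 | step 9 | (3S)-3-Ar-3-[(tert-butyldimethylsilyl)oxy]propanoyl chloride | C=C(C)/C=C/c1cc([C@@H](O[Si](C)(C)C(C)(C)C)CC(=O)Cl)cc(CC=C(C)C)c1OC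
F5 | step 9 | allyl 4-(2,2-dimethyl-4-oxo-4H-1,3-dioxin-6-yl)-3-oxobutanoate | C=CCOC(=O)CC(=O)CC1=CC(=O)OC(C)(C)O1
F6 | step 9 | allyl 2-{(3S)-3-Ar-3-[(tert-butyldimethylsilyl)oxy]propanoyl}-4-(2,2-dimethyl-4-oxo-4H-1,3-dioxin-6-yl)-3-oxobutanoate | C=C(C)/C=C/c1cc([C@@H](O[Si](C)(C)C(C)(C)C)CC(=O)C(C(=O)OCC=C)C(=O)CC2=CC(=O)OC(C)(C)O2)cc(CC=C(C)C)c1OC
F7 | step 9 | 6-{(6S)-6-Ar-6-[(tert-butyldimethylsilyl)oxy]-2,4-dioxohexyl}-2,2-dimethyl-4H-1,3-dioxin-4-one | C=C(C)/C=C/c1cc([C@@H](O[Si](C)(C)C(C)(C)C)CC(=O)CC(=O)CC2=CC(=O)OC(C)(C)O2)cc(CC=C(C)C)c1OC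
F8 | step 5 | methyl 3-bromo-4-[(2-methylbut-3-yn-2-yl)oxy]benzoate | COC(=O)c1ccc(OC(C)(C)C#C)c(Br)c1
F9 | step 5 | methyl 3-bromo-4-[(2-methylbut-3-en-2-yl)oxy]benzoate | COC(=O)c1ccc(OC(C)(C)C=C)c(Br)c1
F10 | step 5 | methyl 3-bromo-4-hydroxy-5-(3-methylbut-2-en-1-yl)benzoate | COC(=O)c1cc(Br)c(O)c(CC=C(C)C)c1
F11 | step 5 | methyl 3-bromo-4-methoxy-5-(3-methylbut-2-en-1-yl)benzoate | COC(=O)c1cc(Br)c(OC)c(CC=C(C)C)c1
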